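Remark on the chemistry: the SMILES fixes no configuration about the C3–C6'' axis and the target has no stereocentre; the route does not control the axis and should give racemic (or freely rotating) material.

Locants: unit 1 is the acacetin half (unprimed; ring B primed), unit 2 the apigenin half (double-primed; ring B triple-primed).

## The problem

The target joins C3 of a 5,7-dihydroxy-4'-methoxyflavone (unit 1) to C6'' of apigenin (unit 2). The C3–C6'' bond is the hard part: C3 is flanked by the C2 aryl group and the C4 carbonyl, C6'' by the oxygen-bearing carbons C5'' and C7'', so any coupling must bring four ortho substituents together. Ring A of unit 2 has two nucleophilic carbons, C6'' and C8'', and a pyranone closed at oxygen onto a C-substituted acylphloroglucinol can end with the substituent at either. Of six phenolic oxygens only O4' is methylated, so the other five need a group removable beside an aryl methyl ether. Strong acid is also excluded at the end, because it can interconvert 6''- and 8''-linked 5,7-dihydroxyflavones by ring opening and reclosure (Wessely–Moser rearrangement). The feature the plan uses is the position of C6'' in ring A of unit 2: it lies para to C8a'', which carries the pyranone oxygen O1'', and between the oxygen-bearing carbons C5'' and C7''. This is the pattern of a 2,6-dialkoxy-1,4-benzoquinone, whose C1 carbonyl carbon stands for C6'', whose ether oxygens stand for O5'' and O7'', and whose C4 carbonyl oxygen stands for O1''. Ring A of unit 2 can therefore enter as an electrophile at C6'' with O1'' already set apart, and the resulting 4-substituted 3,5-dialkoxyphenol has two equivalent ortho carbons, so a pyranone closed at C4''–C4a'' can only be the 6''-linked one.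

## Retrosynthesis

**15 to 14.** Five O–benzyl bonds are cut. Benzyl is chosen over methyl because O4'–CH3 must survive, and hydrogenolysis is neutral, so the 6''/8'' isomerisation cannot start. The forward step must spare two chromone C2=C3 bonds.

**14 to 12 (through 13).** The C4''–C4a'' bond is cut, a closure of ring C of unit 2 at carbon. The neighbouring cut, O1''–C2'' (closure at oxygen), would first need an intermolecular C-acylation of 7, for which ring A of unit 1 competes. In 12 the acid is tethered to the ring it must acylate, and that ring's two ortho carbons are equivalent. The forward reaction needs an activation mild enough for benzyl ethers.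

**12 to 11 to 7 and 10.** The ester is hydrolysed, then the O1''–C2'' enol ether bond is cut. Phenol 7 has one free hydroxyl, so conjugate addition to alkynoate 10 has no site problem. The precursor loses ring B and C2''–C4'' of unit 2.

**7 to 6.** The C6'' hydroxyl and the dienone are traded for the phenol. This is an oxidation-level adjustment, asked only to remove one oxygen without touching the chromone.

**6 to 2 and 4 (through 5).** The C3–C6'' bond is cut, with C3 as carbanion and C6'' as a quinone carbonyl carbon. Against a cross-coupling cut of the same bond, this one needs no halide or boron on either partner, forms the bond by carbonyl addition, and delivers the O1''/O5''/O7'' differentiation for free. Both partners are one step from commercial compounds. The forward reaction must add 1,2 at the right carbonyl and avoid electron transfer.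

**2 from 1; 4 from 3; 10 from 8 (through 9).** These are an O-benzylation, a phenol-to-p-quinone oxidation and an acetylide carboxylation, each a single standard step.

## Roads not taken

Alternative 1: Cut C3–C6'' between two complete flavones and join 3-iodoflavone A1 with 6''-boronate A2 by Suzuki–Miyaura coupling. Reductive elimination from divalent palladium must force four ortho substituents together. A2 is a 2,6-dialkoxyarylboronate, a class that loses boron by protonolysis under the basic conditions. Making A2 needs C6''-selective halogenation that depends on a free 5''-OH, then benzylation of that chelated hydroxyl beside the new substituent, then borylation. The chosen plan needs one step on each partner before the union.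

Alternative 2: Cut C2–C3 and O1–C2 of unit 1 and build ring C around a benzylic carbon. Arylacetic acid A3 would acylate phloroglucinol to deoxybenzoin A4, followed by aroylation with 4-methoxybenzoyl chloride, Baker–Venkataraman transfer and cyclodehydration. A3 requires a para-selective C–C bond formation on 3, where the two ortho carbons compete. The methylene of A4 that must be acylated is flanked by a 2,6-bis(benzyloxy)aryl group, and its four free hydroxyls consume acylating agent. Several steps would rebuild what the chosen plan buys as acacetin and joins in one step.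

Alternative 3: Cut C3–C6'' back to an allyl ether on O5'' and use an aromatic Claisen rearrangement of A5 to A6. C6'' is the only free ortho carbon of O5'', so the site is secured. The rearrangement delivers C3 only as a methylene, however. Ring C and ring A of unit 1 would still need oxidative cleavage, C-acylation of a hindered methylene by a 2,4,6-trioxygenated benzoyl unit, and cyclodehydration. The freed 5''-OH next to the side chain invites benzofuran formation, and para migration to C8'' can compete.

Key step: step 3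

## Route

Step 1
Reactants: 1 acacetin (5,7-dihydroxy-2-(4-methoxyphenyl)-4H-chromen-4-one)
Product: 2 5,7-bis(benzyloxy)-2-(4-methoxyphenyl)-4H-chromen-4-one
Conditions: BnBr (2.5 equiv), K2CO3 (3 equiv), DMF, 80 °C
Reagents that add atoms: benzyl bromide, BrCc1ccccc1
Why: Williamson ether synthesis; the 7-OH reacts readily and the hydrogen-bonded 5-OH follows with excess reagent and heat.

Step 2
Reactants: 3 3,5-bis(benzyloxy)phenol
Product: 4 2,6-bis(benzyloxy)cyclohexa-2,5-diene-1,4-dione
Conditions: (KSO3)2NO (Fremy's salt, 2.5 equiv), KH2PO4, H2O/acetone, 0 °C to rt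
Reagents that add atoms: potassium nitrosodisulfonate, [K+].[K+].[O]N(S(=O)(=O)[O-])S(=O)(=O)[O-]
Why: Teuber oxidation of a phenol with a free para position to the p-quinone; the para carbon lies between the two ether groups, so the quinone has exactly the 2,6-dialkoxy pattern.

Step 3
Reactants: 2 5,7-bis(benzyloxy)-2-(4-methoxyphenyl)-4H-chromen-4-one; 4 2,6-bis(benzyloxy)cyclohexa-2,5-diene-1,4-dione
Product: 6 4-[5,7-bis(benzyloxy)-2-(4-methoxyphenyl)-4-oxo-4H-chromen-3-yl]-3,5-bis(benzyloxy)-4-hydroxycyclohexa-2,5-dien-1-one, via 3-lithioflavone 5 (not isolated)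
Conditions: LiN(i-Pr)2 (1.1 equiv), THF, −78 °C; then added to 4 (1.3 equiv) in THF, −78 °C; aq. NH4Cl
Reagents that add atoms: none
Why: LiN(i-Pr)2 removes H3 of 2, the vinylic proton next to the C4 carbonyl, and O4 holds the lithium of 5; C3 lithiation of flavones at −78 °C and trapping by electrophiles is established. The carbanion adds 1,2 to the C1 carbonyl of 4 to give the alkoxide of p-quinol 6; the closest known reaction type is the addition of aryl- and alkenyllithium reagents to p-benzoquinones to give 4-substituted 4-hydroxycyclohexa-2,5-dienones. The step needs carbonyl selectivity: C4=O of 4 is conjugated with both benzyloxy groups (a doubly vinylogous carbonate) and is deactivated, whereas C1=O has the ether oxygens only on its α-carbons and is the electrophilic one, as in the known regiochemistry of alkoxyquinones. It also needs 1,2-addition to outrun electron transfer to the quinone, which low temperature, inverse addition and a hard localized sp2 carbanion favour. The new C3–C6'' bond forms by attack perpendicular to the quinone plane on a carbon that becomes sp3, so the four flanking groups are not forced into one plane as in a reductive elimination. No ring is closed. The carbinol carbon of 6 carries two identical ring arms and is not a stereocentre. The oxygen of the untouched C4 carbonyl, para to the new bond, is the future O1''.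

Step 4
Reactants: 6 4-[5,7-bis(benzyloxy)-2-(4-methoxyphenyl)-4-oxo-4H-chromen-3-yl]-3,5-bis(benzyloxy)-4-hydroxycyclohexa-2,5-dien-1-one
Product: 7 5,7-bis(benzyloxy)-3-[2,6-bis(benzyloxy)-4-hydroxyphenyl]-2-(4-methoxyphenyl)-4H-chromen-4-one
Conditions: Zn dust, AcOH/THF, rt
Reagents that add atoms: none
Why: Reductive aromatisation of a p-quinol: two-electron reduction of the dienone expels the γ-hydroxyl and gives the phenolate, driven by aromaticity; the chromone and benzyl ethers should not react with Zn in AcOH at rt.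

Step 5
Reactants: 8 1-(benzyloxy)-4-ethynylbenzene
Product: 10 ethyl 3-[4-(benzyloxy)phenyl]prop-2-ynoate, via lithium acetylide 9 (not isolated)
Conditions: n-BuLi, THF, −78 °C; ClCO2Et, −78 °C to rt
Reagents that add atoms: ethyl chloroformate, CCOC(=O)Cl
Why: Deprotonation of a terminal alkyne and acylation of the acetylide with a chloroformate, the standard route to arylpropiolates.

Step 6
Reactants: 7 5,7-bis(benzyloxy)-3-[2,6-bis(benzyloxy)-4-hydroxyphenyl]-2-(4-methoxyphenyl)-4H-chromen-4-one; 10 ethyl 3-[4-(benzyloxy)phenyl]prop-2-ynoate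
Product: 11 ethyl (2Z)-3-[4-(benzyloxy)phenyl]-3-{3,5-bis(benzyloxy)-4-[5,7-bis(benzyloxy)-2-(4-methoxyphenyl)-4-oxo-4H-chromen-3-yl]phenoxy}prop-2-enoate
Conditions: Cs2CO3 (0.3 equiv), DMF, 60 °C
Reagents that add atoms: none
Why: Base-catalysed conjugate addition of a phenoxide to an alkynoate (oxa-Michael addition); anti addition puts the aryloxy group cis to the ester, the (Z) geometry the ring closure needs, and any (E) isomer is carried along. Phenol 7 has a single, unhindered free hydroxyl.

Step 7
Reactants: 11 ethyl (2Z)-3-[4-(benzyloxy)phenyl]-3-{3,5-bis(benzyloxy)-4-[5,7-bis(benzyloxy)-2-(4-methoxyphenyl)-4-oxo-4H-chromen-3-yl]phenoxy}prop-2-enoate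
Product: 12 (2Z)-3-[4-(benzyloxy)phenyl]-3-{3,5-bis(benzyloxy)-4-[5,7-bis(benzyloxy)-2-(4-methoxyphenyl)-4-oxo-4H-chromen-3-yl]phenoxy}prop-2-enoic acid
Conditions: LiOH (3 equiv), THF/MeOH/H2O, rt; then aq. HCl to pH 3
Reagents that add atoms: lithium hydroxide, [Li+].[OH-]
Why: Saponification; β-aryloxycinnamic esters are hydrolysed with the enol ether intact in the Ruhemann sequence, and at rt the fully etherified chromone of unit 1 should not be opened.

Step 8
Reactants: 12 (2Z)-3-[4-(benzyloxy)phenyl]-3-{3,5-bis(benzyloxy)-4-[5,7-bis(benzyloxy)-2-(4-methoxyphenyl)-4-oxo-4H-chromen-3-yl]phenoxy}prop-2-enoic acid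
Product: 14 5,7-bis(benzyloxy)-3-{5,7-bis(benzyloxy)-2-[4-(benzyloxy)phenyl]-4-oxo-4H-chromen-6-yl}-2-(4-methoxyphenyl)-4H-chromen-4-one, via mixed trifluoroacetic anhydride 13 (not isolated)
Conditions: (CF3CO)2O (3 equiv), CH2Cl2, 0 °C to rt
Reagents that add atoms: none
Why: Ruhemann-type flavone synthesis run as an intramolecular Friedel–Crafts acylation: 13 acylates the ring carbon ortho to the enol ether oxygen and closes ring C of unit 2 at C4''–C4a'' (six-membered, closure at carbon). The two ortho carbons of the 4-substituted 3,5-bis(benzyloxy)phenoxy ring are equivalent, so only the 6''-linked chromone can form. Three oxygens activate the ring, which should let a mild activator spare the benzyl ethers, and the acid set free equilibrates any (E) isomer.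

Step 9
Reactants: 14 5,7-bis(benzyloxy)-3-{5,7-bis(benzyloxy)-2-[4-(benzyloxy)phenyl]-4-oxo-4H-chromen-6-yl}-2-(4-methoxyphenyl)-4H-chromen-4-one
Product: 15 5,7-dihydroxy-3-[5,7-dihydroxy-2-(4-hydroxyphenyl)-4-oxo-4H-chromen-6-yl]-2-(4-methoxyphenyl)-4H-chromen-4-one
Conditions: H2 (1 atm), 10% Pd/C, THF/MeOH, rt
Reagents that add atoms: none
Why: Hydrogenolysis of five aryl benzyl ethers; the aryl methyl ether and the chromone double bonds should survive at 1 atm and rt, and the neutral medium excludes acid-promoted 6''/8'' isomerisation.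

## Compound list

1 | acacetin, 5,7-dihydroxy-2-(4-methoxyphenyl)-4H-chromen-4-one | COc1ccc(-c2cc(=O)c3c(O)cc(O)cc3o2)cc1 | starting material
2 | 5,7-bis(benzyloxy)-2-(4-methoxyphenyl)-4H-chromen-4-one | COc1ccc(-c2cc(=O)c3c(OCc4ccccc4)cc(OCc4ccccc4)cc3o2)cc1 | intermediate
3 | 3,5-bis(benzyloxy)phenol | Oc1cc(OCc2ccccc2)cc(OCc2ccccc2)c1 | starting material
4 | 2,6-bis(benzyloxy)cyclohexa-2,5-diene-1,4-dione | O=C1C=C(OCc2ccccc2)C(=O)C(OCc2ccccc2)=C1 | intermediate
5 | [5,7-bis(benzyloxy)-2-(4-methoxyphenyl)-4-oxo-4H-chromen-3-yl]lithium | [Li]c1c(-c2ccc(OC)cc2)oc2cc(OCc3ccccc3)cc(OCc3ccccc3)c2c1=O | intermediate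
6 | 4-[5,7-bis(benzyloxy)-2-(4-methoxyphenyl)-4-oxo-4H-chromen-3-yl]-3,5-bis(benzyloxy)-4-hydroxycyclohexa-2,5-dien-1-one | COc1ccc(-c2oc3cc(OCc4ccccc4)cc(OCc4ccccc4)c3c(=O)c2C2(O)C(OCc3ccccc3)=CC(=O)C=C2OCc2ccccc2)cc1 | intermediate
7 | 5,7-bis(benzyloxy)-3-[2,6-bis(benzyloxy)-4-hydroxyphenyl]-2-(4-methoxyphenyl)-4H-chromen-4-one | COc1ccc(-c2oc3cc(OCc4ccccc4)cc(OCc4ccccc4)c3c(=O)c2-c2c(OCc3ccccc3)cc(O)cc2OCc2ccccc2)cc1 | intermediate
8 | 1-(benzyloxy)-4-ethynylbenzene | C#Cc1ccc(OCc2ccccc2)cc1 | starting material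
9 | {[4-(benzyloxy)phenyl]ethynyl}lithium | [Li]C#Cc1ccc(OCc2ccccc2)cc1 | intermediate
10 | ethyl 3-[4-(benzyloxy)phenyl]prop-2-ynoate | CCOC(=O)C#Cc1ccc(OCc2ccccc2)cc1 | intermediate
11 | ethyl (2Z)-3-[4-(benzyloxy)phenyl]-3-{3,5-bis(benzyloxy)-4-[5,7-bis(benzyloxy)-2-(4-methoxyphenyl)-4-oxo-4H-chromen-3-yl]phenoxy}prop-2-enoate | CCOC(=O)/C=C(\Oc1cc(OCc2ccccc2)c(-c2c(-c3ccc(OC)cc3)oc3cc(OCc4ccccc4)cc(OCc4ccccc4)c3c2=O)c(OCc2ccccc2)c1)c1ccc(OCc2ccccc2)cc1 | intermediate
12 | (2Z)-3-[4-(benzyloxy)phenyl]-3-{3,5-bis(benzyloxy)-4-[5,7-bis(benzyloxy)-2-(4-methoxyphenyl)-4-oxo-4H-chromen-3-yl]phenoxy}prop-2-enoic acid | OC(=O)/C=C(\Oc1cc(OCc2ccccc2)c(-c2c(-c3ccc(OC)cc3)oc3cc(OCc4ccccc4)cc(OCc4ccccc4)c3c2=O)c(OCc2ccccc2)c1)c1ccc(OCc2ccccc2)cc1 | intermediate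
13 | mixed anhydride of 12 with trifluoroacetic acid | FC(F)(F)C(=O)OC(=O)/C=C(\Oc1cc(OCc2ccccc2)c(-c2c(-c3ccc(OC)cc3)oc3cc(OCc4ccccc4)cc(OCc4ccccc4)c3c2=O)c(OCc2ccccc2)c1)c1ccc(OCc2ccccc2)cc1 | intermediate
14 | 5,7-bis(benzyloxy)-3-{5,7-bis(benzyloxy)-2-[4-(benzyloxy)phenyl]-4-oxo-4H-chromen-6-yl}-2-(4-methoxyphenyl)-4H-chromen-4-one | COc1ccc(-c2oc3cc(OCc4ccccc4)cc(OCc4ccccc4)c3c(=O)c2-c2c(OCc3ccccc3)cc3oc(-c4ccc(OCc5ccccc5)cc4)cc(=O)c3c2OCc2ccccc2)cc1 | intermediate
15 | 5,7-dihydroxy-3-[5,7-dihydroxy-2-(4-hydroxyphenyl)-4-oxo-4H-chromen-6-yl]-2-(4-methoxyphenyl)-4H-chromen-4-one | COc1ccc(-c2oc3cc(O)cc(O)c3c(=O)c2-c2c(O)cc3oc(-c4ccc(O)cc4)cc(=O)c3c2O)cc1 | target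

## Step count and risks

Total steps: 9. Longest linear sequence: 7 (steps 1, 3, 4, 6, 7, 8, 9 from acacetin).

**Step 3 (key step).** Several processes can compete with the addition:
- electron transfer from 5 to the quinone, which returns 2 and reduced quinone;
- addition at the C4 carbonyl or conjugate addition;
- fragmentation of 5 by β-elimination of the O1 phenoxide if the solution warms;
- benzylic deprotonation of a benzyl ether;
- slow addition for steric reasons.

Fallback by cross-coupling, from 4 and 5 to 7, bypassing 6: quinone 4 is reduced (Na2S2O4) to 2,6-bis(benzyloxy)benzene-1,4-diol F1. Its unflanked hydroxyl is silylated (TBSCl, imidazole) to 2,6-bis(benzyloxy)-4-[(tert-butyldimethylsilyl)oxy]phenol F2. Triflation (Tf2O, pyridine) gives 2,6-bis(benzyloxy)-4-[(tert-butyldimethylsilyl)oxy]phenyl trifluoromethanesulfonate F3. Lithio species 5 is transmetalated with ZnCl2 to chlorido[5,7-bis(benzyloxy)-2-(4-methoxyphenyl)-4-oxo-4H-chromen-3-yl]zinc F4. Negishi coupling of F4 with F3 (Pd(OAc)2, RuPhos, THF, 60 °C) gives 5,7-bis(benzyloxy)-3-{2,6-bis(benzyloxy)-4-[(tert-butyldimethylsilyl)oxy]phenyl}-2-(4-methoxyphenyl)-4H-chromen-4-one F5, and Bu4NF returns phenol 7.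

**Step 6.** The β-aryl alkynoate is a sluggish acceptor, the phenoxide may attack the ester carbonyl instead, and the addition may reverse on heating. Fallback by addition–elimination at an sp2 carbon, from 7 and 10 to 11: alkynoate 10 is hydrochlorinated (LiCl, AcOH) to ethyl (2Z)-3-[4-(benzyloxy)phenyl]-3-chloroprop-2-enoate F6, and the phenoxide of 7 (Cs2CO3, DMF) displaces chloride to give 11.

**Step 8.** The mixed anhydride of a vinylogous carbonate may not be electrophilic enough, and stronger acid would start cleaving benzyl ethers or the enol ether. Fallback by closure at oxygen, from 7 to 14, bypassing steps 6 to 8: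
- phenol 7 is acetylated (Ac2O, pyridine) to 4-[5,7-bis(benzyloxy)-2-(4-methoxyphenyl)-4-oxo-4H-chromen-3-yl]-3,5-bis(benzyloxy)phenyl acetate F7;
- Fries rearrangement (TiCl4, CH2Cl2) to either equivalent ortho carbon gives 3-[3-acetyl-2,6-bis(benzyloxy)-4-hydroxyphenyl]-5,7-bis(benzyloxy)-2-(4-methoxyphenyl)-4H-chromen-4-one F8;
- Claisen–Schmidt condensation with 4-(benzyloxy)benzaldehyde (KOH, EtOH/THF) gives 5,7-bis(benzyloxy)-3-(2,6-bis(benzyloxy)-3-{(2E)-3-[4-(benzyloxy)phenyl]prop-2-enoyl}-4-hydroxyphenyl)-2-(4-methoxyphenyl)-4H-chromen-4-one F9;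
- oxidative cyclisation (I2, DMSO, 120 °C) onto the only free hydroxyl gives 14.

**Step 9.** Partial saturation of a chromone C2=C3 bond, incomplete cleavage of the flanked benzyl ethers and poor solubility of partly deprotected material are the likely problems. Fallback from 14 to 15 without hydrogen: Lewis-acid debenzylation with BCl3 and pentamethylbenzene as cation scavenger (CH2Cl2, −78 °C), which cleaves aryl benzyl ethers and leaves the aryl methyl ether.

## Further compounds

F1 | step 3 | 2,6-bis(benzyloxy)benzene-1,4-diol | Oc1cc(OCc2ccccc2)c(O)c(OCc2ccccc2)c1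
F2 | step 3 | 2,6-bis(benzyloxy)-4-[(tert-butyldimethylsilyl)oxy]phenol | CC(C)(C)[Si](C)(C)Oc1cc(OCc2ccccc2)c(O)c(OCc2ccccc2)c1
F3 | step 3 | 2,6-bis(benzyloxy)-4-[(tert-butyldimethylsilyl)oxy]phenyl trifluoromethanesulfonate | CC(C)(C)[Si](C)(C)Oc1cc(OCc2ccccc2)c(OS(=O)(=O)C(F)(F)F)c(OCc2ccccc2)c1
F4 | step 3 | chlorido[5,7-bis(benzyloxy)-2-(4-methoxyphenyl)-4-oxo-4H-chromen-3-yl]zinc | Cl[Zn]c1c(-c2ccc(OC)cc2)oc2cc(OCc3ccccc3)cc(OCc3ccccc3)c2c1=O
F5 | step 3 | 5,7-bis(benzyloxy)-3-{2,6-bis(benzyloxy)-4-[(tert-butyldimethylsilyl)oxy]phenyl}-2-(4-methoxyphenyl)-4H-chromen-4-one | COc1ccc(-c2oc3cc(OCc4ccccc4)cc(OCc4ccccc4)c3c(=O)c2-c2c(OCc3ccccc3)cc(O[Si](C)(C)C(C)(C)C)cc2OCc2ccccc2)cc1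
F6 | step 6 | ethyl (2Z)-3-[4-(benzyloxy)phenyl]-3-chloroprop-2-enoate | CCOC(=O)/C=C(\Cl)c1ccc(OCc2ccccc2)cc1
F7 | step 8 | 4-[5,7-bis(benzyloxy)-2-(4-methoxyphenyl)-4-oxo-4H-chromen-3-yl]-3,5-bis(benzyloxy)phenyl acetate | COc1ccc(-c2oc3cc(OCc4ccccc4)cc(OCc4ccccc4)c3c(=O)c2-c2c(OCc3ccccc3)cc(OC(C)=O)cc2OCc2ccccc2)cc1
F8 | step 8 | 3-[3-acetyl-2,6-bis(benzyloxy)-4-hydroxyphenyl]-5,7-bis(benzyloxy)-2-(4-methoxyphenyl)-4H-chromen-4-one | COc1ccc(-c2oc3cc(OCc4ccccc4)cc(OCc4ccccc4)c3c(=O)c2-c2c(OCc3ccccc3)c(C(C)=O)c(O)cc2OCc2ccccc2)cc1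
F9 | step 8 | 5,7-bis(benzyloxy)-3-(2,6-bis(benzyloxy)-3-{(2E)-3-[4-(benzyloxy)phenyl]prop-2-enoyl}-4-hydroxyphenyl)-2-(4-methoxyphenyl)-4H-chromen-4-one | COc1ccc(-c2oc3cc(OCc4ccccc4)cc(OCc4ccccc4)c3c(=O)c2-c2c(OCc3ccccc3)c(C(=O)/C=C/c3ccc(OCc4ccccc4)cc3)c(O)cc2OCc2ccccc2)cc1
F0 | step 9 | none | none
A1 | alternative 1 | 5,7-bis(benzyloxy)-3-iodo-2-(4-methoxyphenyl)-4H-chromen-4-one | COc1ccc(-c2oc3cc(OCc4ccccc4)cc(OCc4ccccc4)c3c(=O)c2I)cc1
A2 | alternative 1 | 5,7-bis(benzyloxy)-2-[4-(benzyloxy)phenyl]-6-(4,4,5,5-tetramethyl-1,3,2-dioxaborolan-2-yl)-4H-chromen-4-one | CC1(C)OB(OC1(C)C)c1c(OCc2ccccc2)cc2oc(-c3ccc(OCc4ccccc4)cc3)cc(=O)c2c1OCc1ccccc1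
A3 | alternative 2 | 2-[2,6-bis(benzyloxy)-4-hydroxyphenyl]acetic acid | OC(=O)Cc1c(OCc2ccccc2)cc(O)cc1OCc1ccccc1
A4 | alternative 2 | 2-[2,6-bis(benzyloxy)-4-hydroxyphenyl]-1-(2,4,6-trihydroxyphenyl)ethan-1-one | O=C(Cc1c(OCc2ccccc2)cc(O)cc1OCc1ccccc1)c1c(O)cc(O)cc1O
A5 | alternative 3 | 7-(benzyloxy)-2-[4-(benzyloxy)phenyl]-5-{[2-(4-methoxyphenyl)prop-2-en-1-yl]oxy}-4H-chromen-4-one | C=C(COc1cc(OCc2ccccc2)cc2oc(-c3ccc(OCc4ccccc4)cc3)cc(=O)c12)c1ccc(OC)cc1
A6 | alternative 3 | 7-(benzyloxy)-2-[4-(benzyloxy)phenyl]-5-hydroxy-6-[2-(4-methoxyphenyl)prop-2-en-1-yl]-4H-chromen-4-one | C=C(Cc1c(O)c2c(=O)cc(-c3ccc(OCc4ccccc4)cc3)oc2cc1OCc1ccccc1)c1ccc(OC)cc1
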